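**Retrosynthetic overview**

- The target, 5-henicosyl-1H-pyrrole-2-carbaldehyde, is traced back through its carbinol to methyl 5-henicosyl-1H-pyrrole-2-carboxylate, and this to the corresponding 3-pyrroline by dehydrogenation.
- The strategy rests on C3 and C4 of the pyrrole ring being unsubstituted CH carbons. Their bond is cut as the product double bond of a ring-closing metathesis between two vinyl groups on the carbons that become C2 (ester) and C5 (henicosyl chain).
- The metathesis substrate, the ammonium chloride of methyl 2-(tetracos-1-en-3-ylamino)but-3-enoate, comes from esterification of the amino acid made by Petasis coupling of tetracos-1-en-3-amine, glyoxylic acid and vinylboronic acid pinacol ester.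
- The allylic amine comes from 1-docosanol by oxidation, sulfinyl imine formation, vinyl Grignard addition and removal of the sulfinyl group.
- Ring order: the only ring, the pyrrole, is closed as a 3-pyrroline in step 7 and aromatised in step 8.

Key step: step 7

Remark on the chemistry: the two sp3 carbons created in steps 3 and 5 both end as sp2 carbons of the pyrrole, so racemic tert-butanesulfinamide is used and all intermediates are carried as racemates or diastereomer mixtures. The target has no stereocentre.

**Route**

Step 1
Reactants: 1 1-docosanol
Product: 2 docosanal
Conditions: TEMPO (10 mol%), PhI(OAc)2 (1.1 equiv), CH2Cl2, 30 °C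
Reagents that add atoms: none
Why: Oxoammonium-catalysed alcohol oxidation (TEMPO with a hypervalent iodine co-oxidant) should stop at the aldehyde because no water is present to form the hydrate needed for over-oxidation.

Step 2
Reactants: 2 docosanal; 3 racemic 2-methylpropane-2-sulfinamide
Product: 4 (E)-N-docosylidene-2-methylpropane-2-sulfinamide
Conditions: Ti(OEt)4 (2 equiv), THF, rt; brine, filtration
Reagents that add atoms: none
Why: Ellman condensation, in which Ti(OEt)4 serves as Lewis acid and water scavenger, should give the E-aldimine without aldol self-condensation of the enolisable aldehyde.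

Step 3
Reactants: 4 (E)-N-docosylidene-2-methylpropane-2-sulfinamide; 5 vinylmagnesium bromide
Product: 6 N-(tetracos-1-en-3-yl)-2-methylpropane-2-sulfinamide (racemic, diastereomer mixture)
Conditions: CH2=CHMgBr (1.0 M in THF, 1.5 equiv), CH2Cl2, −78 to −40 °C; aq NH4Cl
Reagents that add atoms: none
Why: Grignard 1,2-addition to an N-sulfinyl aldimine, whose electron-poor C=N favours addition over α-deprotonation; the new carbinamine centre is biased by sulfur through a cyclic magnesium-bridged transition state, but its configuration is of no consequence because it becomes C5 of the pyrrole.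

Step 4
Reactants: 6 N-(tetracos-1-en-3-yl)-2-methylpropane-2-sulfinamide
Product: 8 tetracos-1-en-3-amine (racemic), via tetracos-1-en-3-aminium chloride 7 (not isolated)
Conditions: HCl (4 M in dioxane, 2 equiv), MeOH, rt; then aq NaOH, extraction
Reagents that add atoms: none
Why: Acidic methanolysis of the S–N bond (standard sulfinamide cleavage) should release the amine salt and methyl tert-butanesulfinate without touching the isolated vinyl group, and base work-up gives the free amine.

Step 5
Reactants: 8 tetracos-1-en-3-amine; 9 glyoxylic acid (used as its monohydrate); 10 vinylboronic acid pinacol ester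
Product: 12 2-(tetracos-1-en-3-ylamino)but-3-enoic acid (diastereomer mixture), via the imino acid 11 (not isolated)
Conditions: HFIP/CH2Cl2 (1:4), 40 °C; aqueous work-up
Reagents that add atoms: none
Why: Petasis borono-Mannich reaction, in which the carboxylate of the iminium formed from 8 and 9 binds boron and the resulting ate complex delivers the vinyl group to the iminium carbon; the new α-centre is not controlled and need not be, since it becomes C2 of the pyrrole, and the α-branched amine should resist a second alkylation.

Step 6
Reactants: 12 2-(tetracos-1-en-3-ylamino)but-3-enoic acid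
Product: 13 methyl 2-(tetracos-1-en-3-ylamino)but-3-enoate hydrochloride (diastereomer mixture)
Conditions: SOCl2 (3 equiv) added to MeOH at 0 °C, then 12, CH2Cl2 co-solvent, 45 °C; evaporation
Reagents that add atoms: methanol, CO; thionyl chloride, O=S(Cl)Cl (source of the chloride counter-ion through HCl formed in the flask)
Why: Fischer-type esterification with HCl generated in the flask keeps nitrogen protonated throughout, which should prevent base-induced migration of the β,γ-double bond into conjugation and gives directly the ammonium salt needed for metathesis.

Step 7
Reactants: 13 methyl 2-(tetracos-1-en-3-ylamino)but-3-enoate hydrochloride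
Product: 15 methyl 5-henicosyl-2,5-dihydro-1H-pyrrole-2-carboxylate (cis and trans mixture), via the 3-pyrrolinium chloride 14 (not isolated)
Conditions: second-generation Grubbs catalyst RuCl2(=CHPh)(H2IMes)(PCy3) (5 mol%), 1,4-benzoquinone (10 mol%), CH2Cl2 (0.01 M), 40 °C, argon sparge; then aq NaHCO3
Reagents that add atoms: none
Why: The ruthenium benzylidene exchanges with one of the two monosubstituted vinyl groups of 13 to give a substrate-bound alkylidene, which adds across the second vinyl group in a [2+2] cycloaddition, and cycloreversion of the ruthenacyclobutane releases the ring and a ruthenium methylidene that carries the chain with loss of ethylene. The closest known reaction type is ring-closing metathesis of diallylammonium salts to 3-pyrrolinium salts. The single ring is closed at the C3–C4 bond as a five-membered ring from a 1,6-diene, a highly favourable ring size for this cyclisation, and the cis double bond is enforced by the ring. No stereocentre is created; the two allylic centres are carried as a cis and trans mixture and both are erased in step 8. The step needs cyclisation to win over intermolecular metathesis, catalyst poisoning by nitrogen and hydride-mediated alkene migration: high dilution and the 1,6-diene geometry should secure the first, the protonated nitrogen has no lone pair to bind ruthenium, and benzoquinone intercepts ruthenium hydrides. Regiochemistry is not in question because the ester and the chain already sit on the carbons that become C2 and C5.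

Step 8
Reactants: 15 methyl 5-henicosyl-2,5-dihydro-1H-pyrrole-2-carboxylate
Product: 16 methyl 5-henicosyl-1H-pyrrole-2-carboxylate
Conditions: DDQ (1.05 equiv), toluene, 0 °C to rt
Reagents that add atoms: none
Why: Quinone dehydrogenation, in which hydride abstraction from a C–H that is allylic and α to nitrogen followed by proton loss and tautomerisation gives the aromatic pyrrole; the limited charge of DDQ should spare the α-methylene of the chain.

Step 9
Reactants: 16 methyl 5-henicosyl-1H-pyrrole-2-carboxylate
Product: 17 (5-henicosyl-1H-pyrrol-2-yl)methanol
Conditions: LiAlH4 (2 equiv), THF, 0 °C; then H2O, 15% aq NaOH, H2O; used crude at once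
Reagents that add atoms: none
Why: Hydride reduction of the ester to the primary alcohol with LiAlH4, held at 0 °C and worked up under basic conditions so that loss of the oxygen from the N-metallated carbinol (azafulvene formation) and acid-induced oligomerisation are avoided.

Step 10
Reactants: 17 (5-henicosyl-1H-pyrrol-2-yl)methanol
Product: 18 5-henicosyl-1H-pyrrole-2-carbaldehyde (target)
Conditions: activated MnO2 (10 equiv), CH2Cl2, rt
Reagents that add atoms: none
Why: MnO2 oxidation of an activated, benzylic-type pyrrolylmethanol to the aldehyde under neutral conditions should give the stable vinylogous formamide without over-oxidation.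

**Compound list**

1 | 1-docosanol | CCCCCCCCCCCCCCCCCCCCCCO | starting material
2 | docosanal | CCCCCCCCCCCCCCCCCCCCCC=O | intermediate
3 | racemic 2-methylpropane-2-sulfinamide (tert-butanesulfinamide) | CC(C)(C)S(N)=O | starting material
4 | (E)-N-docosylidene-2-methylpropane-2-sulfinamide | CCCCCCCCCCCCCCCCCCCCC/C=N/S(=O)C(C)(C)C | intermediate
5 | vinylmagnesium bromide | C=C[Mg]Br | starting material
6 | N-(tetracos-1-en-3-yl)-2-methylpropane-2-sulfinamide (racemic, diastereomer mixture) | CCCCCCCCCCCCCCCCCCCCCC(C=C)NS(=O)C(C)(C)C | intermediate
7 | tetracos-1-en-3-aminium chloride (not isolated) | CCCCCCCCCCCCCCCCCCCCCC(C=C)[NH3+].[Cl-] | intermediate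
8 | tetracos-1-en-3-amine (racemic) | CCCCCCCCCCCCCCCCCCCCCC(N)C=C | intermediate
9 | glyoxylic acid (used as its monohydrate) | O=CC(=O)O | starting material
10 | vinylboronic acid pinacol ester | C=CB1OC(C)(C)C(C)(C)O1 | starting material
11 | 2-(tetracos-1-en-3-ylimino)acetic acid (not isolated) | CCCCCCCCCCCCCCCCCCCCCC(C=C)N=CC(=O)O | intermediate
12 | 2-(tetracos-1-en-3-ylamino)but-3-enoic acid (diastereomer mixture) | CCCCCCCCCCCCCCCCCCCCCC(C=C)NC(C=C)C(=O)O | intermediate
13 | methyl 2-(tetracos-1-en-3-ylamino)but-3-enoate hydrochloride (diastereomer mixture) | CCCCCCCCCCCCCCCCCCCCCC(C=C)[NH2+]C(C=C)C(=O)OC.[Cl-] | intermediate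
14 | methyl 5-henicosyl-2,5-dihydro-1H-pyrrol-1-ium-2-carboxylate chloride (cis and trans mixture, not isolated) | CCCCCCCCCCCCCCCCCCCCCC1C=CC(C(=O)OC)[NH2+]1.[Cl-] | intermediate
15 | methyl 5-henicosyl-2,5-dihydro-1H-pyrrole-2-carboxylate (cis and trans mixture) | CCCCCCCCCCCCCCCCCCCCCC1C=CC(C(=O)OC)N1 | intermediate
16 | methyl 5-henicosyl-1H-pyrrole-2-carboxylate | CCCCCCCCCCCCCCCCCCCCCc1ccc(C(=O)OC)[nH]1 | intermediate
17 | (5-henicosyl-1H-pyrrol-2-yl)methanol | CCCCCCCCCCCCCCCCCCCCCc1ccc(CO)[nH]1 | intermediate
18 | 5-henicosyl-1H-pyrrole-2-carbaldehyde | CCCCCCCCCCCCCCCCCCCCCc1ccc(C=O)[nH]1 | target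

**Summary**

Total step count: 10. Longest linear sequence: 10 steps, from 1-docosanol 1 to the target 18.

Steps most likely to fail:

Step 5 (Petasis coupling). Transfer of the unsubstituted vinyl group from the pinacol boronate to the iminium carbon may be too slow, so that the imino acid decomposes or the amine is consumed in side reactions. The fallback sets out from amine 8 and uses a more nucleophilic alkenylboron partner whose extra substituent is lost in the metathesis. Petasis coupling of 8 with glyoxylic acid 9 and (E)-styrylboronic acid should give (E)-4-phenyl-2-(tetracos-1-en-3-ylamino)but-3-enoic acid F1. Esterification as in step 6 should give methyl (E)-4-phenyl-2-(tetracos-1-en-3-ylamino)but-3-enoate hydrochloride F2. Ring-closing metathesis of F2 under the conditions of step 7 should start at the vinyl group, close onto the styryl double bond and expel styrene in place of ethylene. It comes back to the route at the 3-pyrrolinium chloride 14.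

Step 7 (ring-closing metathesis). The catalyst may be deactivated by traces of free amine, or ruthenium hydrides may move the vinylglycine double bond into conjugation faster than the ring closes. The fallback sets out from 13 and replaces the ammonium masking by a non-basic amide. Treatment of 13 with trifluoroacetic anhydride and pyridine in CH2Cl2 at 0 °C should give methyl 2-[2,2,2-trifluoro-N-(tetracos-1-en-3-yl)acetamido]but-3-enoate F3. Ring-closing metathesis of this neutral diene with the same catalyst should give methyl 5-henicosyl-1-(trifluoroacetyl)-2,5-dihydro-1H-pyrrole-2-carboxylate F4. Methanolysis of the trifluoroacetamide with K2CO3 in MeOH returns to the route at 15. Any double-bond isomer of 15 formed under these basic conditions is at the same oxidation level and should converge on 16 in step 8.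

Step 9 (ester reduction). The N-metallated carbinol may lose its oxygen to an azafulvene that is reduced further to the 2-methylpyrrole, or the free carbinol may oligomerise during work-up. The fallback sets out from 16 and gives up the ester carbon in favour of a formylation. Saponification with NaOH in aqueous ethanol should give 5-henicosyl-1H-pyrrole-2-carboxylic acid F5. Thermal decarboxylation in ethanolamine at about 170 °C should give 2-henicosyl-1H-pyrrole F6. Vilsmeier–Haack formylation with POCl3 and DMF, followed by aqueous sodium acetate, should take place at the free α-position. It comes back to the route at the target 18, so step 10 is bypassed.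

**Further compounds**

F1 | step 5 | (E)-4-phenyl-2-(tetracos-1-en-3-ylamino)but-3-enoic acid | CCCCCCCCCCCCCCCCCCCCCC(C=C)NC(/C=C/c1ccccc1)C(=O)O
F2 | step 5 | methyl (E)-4-phenyl-2-(tetracos-1-en-3-ylamino)but-3-enoate hydrochloride | CCCCCCCCCCCCCCCCCCCCCC(C=C)[NH2+]C(/C=C/c1ccccc1)C(=O)OC.[Cl-]
F3 | step 7 | methyl 2-[2,2,2-trifluoro-N-(tetracos-1-en-3-yl)acetamido]but-3-enoate | CCCCCCCCCCCCCCCCCCCCCC(C=C)N(C(=O)C(F)(F)F)C(C=C)C(=O)OC
F4 | step 7 | methyl 5-henicosyl-1-(trifluoroacetyl)-2,5-dihydro-1H-pyrrole-2-carboxylate | CCCCCCCCCCCCCCCCCCCCCC1C=CC(C(=O)OC)N1C(=O)C(F)(F)F
F5 | step 9 | 5-henicosyl-1H-pyrrole-2-carboxylic acid | CCCCCCCCCCCCCCCCCCCCCc1ccc(C(=O)O)[nH]1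
F6 | step 9 | 2-henicosyl-1H-pyrrole | CCCCCCCCCCCCCCCCCCCCCc1ccc[nH]1
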